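## Retrosynthetic overview

- The plan rests on ring B. The four adjacent atoms C1'–C4' carry, in order, the C3 carbon of ring C, OH, prenyl and OH, so the prenyl carbon C3' lies between both oxygens. This pattern is assembled from open-chain parts and not by substituting a resorcinol.
- Ring B is cut at C2'–C3', C4'–C5' and C1'–C2'. A chroman-3-yl diazo enone supplies C1', C6', C5', C2' and O2' as a vinylketene, and a prenyl siloxyalkyne supplies C3', C4' and O4'.
- The diazo enone comes from a chroman-3-carboxylic acid by reduction, oxidation/Wittig and diazo transfer. C3 is set by asymmetric hydrogenation of the 2H-chromene-3-carboxylic acid.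
- Ring C comes from a salicylaldehyde and acrylonitrile. The C6 prenyl comes from O5 by an aromatic Claisen shift, because C6 is the only free ortho position.
- Order of rings: A (bought), C (step 3), B (step 13). Two acid-free deprotections end the route.

Key step: step 13

Assumption: the ligand antipode in step 8 is assigned by analogy with (E)-2-methylcinnamic acid (same alkene geometry, reversed CIP ranking of CH2O against CH2Ar); if the other face were hydrogenated, (S)-H8-BINAP would be used and nothing else would change.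

## Route

Step 1
Reactants: 1 2,4,6-trihydroxybenzaldehyde
Product: 2 2,6-dihydroxy-4-(methoxymethoxy)benzaldehyde
Conditions: MOMCl (1.0 equiv), i-Pr2NEt (1.1 equiv), THF, 0 °C
Reagents that add atoms: chloromethyl methyl ether, COCCl
Why: Selective Williamson-type O-alkylation: the 4-OH is the most acidic hydroxyl and the only one not hydrogen-bonded to the formyl oxygen, so one equivalent of MOMCl should take it first and leave a symmetric diol with two equivalent OH groups.

Step 2
Reactants: 2 2,6-dihydroxy-4-(methoxymethoxy)benzaldehyde; 3 2-methylbut-3-yn-2-ol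
Product: 5 2-hydroxy-4-(methoxymethoxy)-6-[(2-methylbut-3-yn-2-yl)oxy]benzaldehyde, via 2-methylbut-3-yn-2-yl trifluoroacetate 4 (not isolated)
Conditions: 3, (CF3CO)2O, DBU, MeCN, 0 °C; then added to 2, DBU, CuCl2·2H2O (0.1 mol %), MeCN, 0 °C
Reagents that add atoms: none
Why: Copper-catalysed O-propargylation of a phenol with a tertiary propargylic trifluoroacetate suits electron-poor phenols such as 2; the two OH groups are equivalent, so no regiochemical question arises, and the chelated, crowded OH left in 5 should resist a second alkylation.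

Step 3
Reactants: 5 2-hydroxy-4-(methoxymethoxy)-6-[(2-methylbut-3-yn-2-yl)oxy]benzaldehyde; 6 acrylonitrile
Product: 7 7-(methoxymethoxy)-5-[(2-methylbut-3-yn-2-yl)oxy]-2H-chromene-3-carbonitrile
Conditions: acrylonitrile (excess, neat), DABCO (0.5 equiv), 75 °C
Reagents that add atoms: none
Why: The DABCO-promoted chromene annulation of a salicylaldehyde with an acrylic acceptor (Baylis–Hillman/oxa-Michael addition and loss of water) closes ring C through O1–C2 and C3–C4; acrylonitrile cannot lactonise to a coumarin as an acrylate ester can, and 75 °C lies below the temperature at which the aryl propargyl ether rearranges.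

Step 4
Reactants: 7 7-(methoxymethoxy)-5-[(2-methylbut-3-yn-2-yl)oxy]-2H-chromene-3-carbonitrile
Product: 8 7-(methoxymethoxy)-5-[(2-methylbut-3-en-2-yl)oxy]-2H-chromene-3-carbonitrile
Conditions: H2 (1 atm), Pd/CaCO3 poisoned with Pb(OAc)2 (Lindlar catalyst), quinoline, EtOAc, rt
Reagents that add atoms: none
Why: Lindlar semihydrogenation stops at the terminal alkene, and the poisoned catalyst leaves the conjugated trisubstituted C3=C4 bond and the nitrile alone.

Step 5
Reactants: 8 7-(methoxymethoxy)-5-[(2-methylbut-3-en-2-yl)oxy]-2H-chromene-3-carbonitrile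
Product: 10 5-hydroxy-7-(methoxymethoxy)-6-(3-methylbut-2-en-1-yl)-2H-chromene-3-carbonitrile, via cyclohexadienone 9 (not isolated)
Conditions: toluene, 120 °C, sealed tube, Ar
Reagents that add atoms: none
Why: In this aromatic Claisen rearrangement the [3,3] shift inverts the 1,1-dimethylallyl group to a prenyl group and can end only at C6, because the other ortho position C4a bears no hydrogen, after which dienone 9 enolises to the phenol; the gem-dimethyl group lets the shift run at moderate temperature.

Step 6
Reactants: 10 5-hydroxy-7-(methoxymethoxy)-6-(3-methylbut-2-en-1-yl)-2H-chromene-3-carbonitrile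
Product: 11 5-methoxy-7-(methoxymethoxy)-6-(3-methylbut-2-en-1-yl)-2H-chromene-3-carbonitrile
Conditions: MeI, K2CO3, DMF, rt
Reagents that add atoms: iodomethane, CI
Why: Williamson methylation of the only free phenol fixes the 5-OMe group, and nitrile, acetal and alkenes are inert to these conditions.

Step 7
Reactants: 11 5-methoxy-7-(methoxymethoxy)-6-(3-methylbut-2-en-1-yl)-2H-chromene-3-carbonitrile
Product: 12 5-methoxy-7-(methoxymethoxy)-6-(3-methylbut-2-en-1-yl)-2H-chromene-3-carboxylic acid
Conditions: NaOH (10 % aq), EtOH, reflux; then 1 M HCl, 0 °C, to pH 3–4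
Reagents that add atoms: sodium hydroxide, [Na+].[OH-]; water, O
Why: Alkaline nitrile hydrolysis is the usual passage from 2H-chromene-3-carbonitriles to the acids; MOM ether, methyl ether and prenyl group are base-stable, and the short cold acidification spares the acetal.

Step 8
Reactants: 12 5-methoxy-7-(methoxymethoxy)-6-(3-methylbut-2-en-1-yl)-2H-chromene-3-carboxylic acid
Product: 13 (3S)-5-methoxy-7-(methoxymethoxy)-6-(3-methylbut-2-en-1-yl)chroman-3-carboxylic acid
Conditions: Ru(OAc)2[(R)-H8-BINAP] (1 mol %), H2 (5 atm), MeOH, 25 °C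
Reagents that add atoms: none
Why: In this carboxylate-directed asymmetric hydrogenation of an α-substituted cinnamic-type acid the substrate binds to ruthenium as its carboxylate, the chiral diphosphine opens only one face of C3=C4 to H2 and so sets C3 as S, and the prenyl alkene, which has no binding group, should stay untouched as isolated trisubstituted alkenes do with this catalyst class.

Step 9
Reactants: 13 (3S)-5-methoxy-7-(methoxymethoxy)-6-(3-methylbut-2-en-1-yl)chroman-3-carboxylic acid
Product: 14 [(3R)-5-methoxy-7-(methoxymethoxy)-6-(3-methylbut-2-en-1-yl)chroman-3-yl]methanol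
Conditions: LiAlH4, THF, 0 °C → rt; then H2O
Reagents that add atoms: none
Why: Hydride reduction of the acid runs through the carboxylate, which is not enolised, so the arrangement at C3 is kept (the descriptor becomes R only through CIP ranking), and ethers, acetal and alkene are inert.

Step 10
Reactants: 14 [(3R)-5-methoxy-7-(methoxymethoxy)-6-(3-methylbut-2-en-1-yl)chroman-3-yl]methanol; 15 1-(triphenylphosphoranylidene)propan-2-one
Product: 17 (3E)-4-[(3R)-5-methoxy-7-(methoxymethoxy)-6-(3-methylbut-2-en-1-yl)chroman-3-yl]but-3-en-2-one, via aldehyde 16 (not isolated)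
Conditions: Dess–Martin periodinane, NaHCO3, CH2Cl2, 0 °C → rt; then 15, same flask, rt → 40 °C
Reagents that add atoms: none
Why: Dess–Martin oxidation followed in the same flask by Wittig olefination with the stabilised ylide gives the E-enone; the β-aryloxy aldehyde 16, which is prone to enolisation and retro-oxa-Michael opening, never meets a base stronger than the ylide, so C3 should hold.

Step 11
Reactants: 17 (3E)-4-[(3R)-5-methoxy-7-(methoxymethoxy)-6-(3-methylbut-2-en-1-yl)chroman-3-yl]but-3-en-2-one
Product: 19 (3E)-1-diazo-4-[(3R)-5-methoxy-7-(methoxymethoxy)-6-(3-methylbut-2-en-1-yl)chroman-3-yl]but-3-en-2-one, via trifluoroacetyl diketone 18 (not isolated)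
Conditions: LiN(SiMe3)2, THF, −78 °C; CF3CO2CH2CF3, −78 °C; cold dilute HCl wash; then MsN3, Et3N, H2O (1 equiv), MeCN, rt
Reagents that add atoms: methanesulfonyl azide, CS(=O)(=O)N=[N+]=[N-]
Why: In this detrifluoroacetylative (Regitz-type deacylative) diazo transfer the amide base at −78 °C removes the kinetic α' methyl proton and not the γ proton at C3, trifluoroacetylation activates that carbon, and the sulfonyl azide then delivers N2 with loss of the trifluoroacetyl group, a sequence suited to enones whose C=C bond would add diazomethane.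

Step 12
Reactants: 20 ethyl 4-methylpent-3-enoate
Product: 23 triisopropyl[(5-methylhex-4-en-1-yn-1-yl)oxy]silane, via dibromo enolate 21 (not isolated), via lithium ynolate 22 (not isolated)
Conditions: CH2Br2 (2.2 equiv), lithium 2,2,6,6-tetramethylpiperidide (LiTMP, 2.2 equiv), THF, −78 °C; 20; n-BuLi, −78 °C → rt; TIPSCl, 0 °C → rt
Reagents that add atoms: dibromomethane, BrCBr; chlorotriisopropylsilane, CC(C)[Si](Cl)(C(C)C)C(C)C
Why: This is a Kowalski ester homologation stopped at the ynolate: LiCHBr2 adds to the ester, enolate 21 undergoes Br/Li exchange and a 1,2-shift of the prenyl group onto the carbenoid carbon to give ynolate 22, and the bulky silyl chloride traps it on oxygen.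

Step 13
Reactants: 19 (3E)-1-diazo-4-[(3R)-5-methoxy-7-(methoxymethoxy)-6-(3-methylbut-2-en-1-yl)chroman-3-yl]but-3-en-2-one; 23 triisopropyl[(5-methylhex-4-en-1-yn-1-yl)oxy]silane
Product: 28 licoricidin 7-O-methoxymethyl 4'-O-triisopropylsilyl ether, via vinylketene 24 (not isolated), via alkenylcyclobutenone 25 (not isolated), via dienylketene 26 (not isolated), via cyclohexadienone 27 (not isolated)
Conditions: 23 (1.5 equiv), ClCH2CH2Cl (0.3 M), hν (254 nm, low-pressure Hg lamps, quartz), rt, Ar; then 80 °C
Reagents that add atoms: none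
Why: This is the Danheiser benzannulation in its diazo ketone version: light expels N2 from 19 with migration of the alkenyl group (photochemical Wolff rearrangement) to vinylketene 24, and the ketene C=C bond adds siloxyalkyne 23 in a [2+2] cycloaddition to give 4-alkenylcyclobutenone 25 (bonds C2'–C3' and C4'–C5'). Four-electron electrocyclic opening of 25, by light or at 80 °C, gives dienylketene 26, and ring B closes by a thermal disrotatory six-electron electrocyclisation that joins C1' to C2', after which dienone 27 tautomerises to phenol 28. The closest known reaction type is this same annulation of α'-diazo enones and aryl diazo ketones with triisopropylsiloxyalkynes, which gives resorcinol monosilyl ethers. The one selectivity needed is the orientation of the [2+2] step, and substrate polarity secures it: the prenyl-bearing alkyne carbon is the nucleophilic β-carbon of the ynol ether and bonds to the electrophilic ketene carbonyl carbon, so C3' ends between the former ketone oxygen (2'-OH) and the siloxy carbon C4', while the unactivated prenyl alkenes cannot compete as ketenophiles. No lasting stereocentre is formed (the sp3 ring carbons of 25 and 27 become aromatic), and C3 is kept because the medium is neutral and aprotic and H3 takes no part while the side-chain alkene stays E. The excess of 23 keeps ketene 24 from acylating the phenol already formed.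

Step 14
Reactants: 28 licoricidin 7-O-methoxymethyl 4'-O-triisopropylsilyl ether
Product: 30 licoricidin 4'-O-triisopropylsilyl ether, via bis(trimethylsilyl) ether 29 (not isolated)
Conditions: Me3SiOTf (4 equiv), 2,2'-bipyridyl (6 equiv), MeCN, 0 °C → rt; then H2O, rt
Reagents that add atoms: none
Why: The silyl triflate/2,2'-bipyridyl cleavage of an aromatic MOM ether turns the aryl acetal into the aryl trimethylsilyl ether (and silylates the 2'-OH), and water then frees both phenols; because no free Brønsted acid is present, the o-prenylphenol pairs O7/C6 and O2'/C3' should not close to 2,2-dimethylchromans, and the TIPS and methyl ethers stay.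

Step 15
Reactants: 30 licoricidin 4'-O-triisopropylsilyl ether
Product: 31 licoricidin, (3R)
Conditions: n-Bu4NF, AcOH (1:1), THF, 0 °C, Ar
Reagents that add atoms: none
Why: Fluoride desilylation of the aryl silyl ether, buffered with acetic acid so that the electron-rich phenolates are not exposed to air oxidation, touches neither the prenyl groups nor C3.

## Compound list

1 | 2,4,6-trihydroxybenzaldehyde | O=Cc1c(O)cc(O)cc1O | starting material
2 | 2,6-dihydroxy-4-(methoxymethoxy)benzaldehyde | O=Cc1c(O)cc(OCOC)cc1O | intermediate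
3 | 2-methylbut-3-yn-2-ol | CC(C)(O)C#C | starting material
4 | 2-methylbut-3-yn-2-yl trifluoroacetate | CC(C)(C#C)OC(=O)C(F)(F)F | intermediate
5 | 2-hydroxy-4-(methoxymethoxy)-6-[(2-methylbut-3-yn-2-yl)oxy]benzaldehyde | O=Cc1c(O)cc(OCOC)cc1OC(C)(C)C#C | intermediate
6 | acrylonitrile | C=CC#N | starting material
7 | 7-(methoxymethoxy)-5-[(2-methylbut-3-yn-2-yl)oxy]-2H-chromene-3-carbonitrile | N#CC1=Cc2c(OC(C)(C)C#C)cc(OCOC)cc2OC1 | intermediate
8 | 7-(methoxymethoxy)-5-[(2-methylbut-3-en-2-yl)oxy]-2H-chromene-3-carbonitrile | N#CC1=Cc2c(OC(C)(C)C=C)cc(OCOC)cc2OC1 | intermediate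
9 | 7-(methoxymethoxy)-6-(3-methylbut-2-en-1-yl)-5-oxo-5,6-dihydro-2H-chromene-3-carbonitrile (Claisen dienone, C6 unassigned) | N#CC1=CC2=C(C=C(OCOC)C(CC=C(C)C)C2=O)OC1 | intermediate
10 | 5-hydroxy-7-(methoxymethoxy)-6-(3-methylbut-2-en-1-yl)-2H-chromene-3-carbonitrile | N#CC1=Cc2c(O)c(CC=C(C)C)c(OCOC)cc2OC1 | intermediate
11 | 5-methoxy-7-(methoxymethoxy)-6-(3-methylbut-2-en-1-yl)-2H-chromene-3-carbonitrile | N#CC1=Cc2c(OC)c(CC=C(C)C)c(OCOC)cc2OC1 | intermediate
12 | 5-methoxy-7-(methoxymethoxy)-6-(3-methylbut-2-en-1-yl)-2H-chromene-3-carboxylic acid | OC(=O)C1=Cc2c(OC)c(CC=C(C)C)c(OCOC)cc2OC1 | intermediate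
13 | (3S)-5-methoxy-7-(methoxymethoxy)-6-(3-methylbut-2-en-1-yl)chroman-3-carboxylic acid | COc1c(CC=C(C)C)c(OCOC)cc2c1C[C@H](C(=O)O)CO2 | intermediate
14 | [(3R)-5-methoxy-7-(methoxymethoxy)-6-(3-methylbut-2-en-1-yl)chroman-3-yl]methanol | COc1c(CC=C(C)C)c(OCOC)cc2c1C[C@H](CO)CO2 | intermediate
15 | 1-(triphenylphosphoranylidene)propan-2-one | CC(=O)C=P(c1ccccc1)(c1ccccc1)c1ccccc1 | starting material
16 | (3S)-5-methoxy-7-(methoxymethoxy)-6-(3-methylbut-2-en-1-yl)chroman-3-carbaldehyde | COc1c(CC=C(C)C)c(OCOC)cc2c1C[C@H](C=O)CO2 | intermediate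
17 | (3E)-4-[(3R)-5-methoxy-7-(methoxymethoxy)-6-(3-methylbut-2-en-1-yl)chroman-3-yl]but-3-en-2-one | COc1c(CC=C(C)C)c(OCOC)cc2c1C[C@H](/C=C/C(C)=O)CO2 | intermediate
18 | (5E)-1,1,1-trifluoro-6-[(3R)-5-methoxy-7-(methoxymethoxy)-6-(3-methylbut-2-en-1-yl)chroman-3-yl]hex-5-ene-2,4-dione | COc1c(CC=C(C)C)c(OCOC)cc2c1C[C@H](/C=C/C(=O)CC(=O)C(F)(F)F)CO2 | intermediate
19 | (3E)-1-diazo-4-[(3R)-5-methoxy-7-(methoxymethoxy)-6-(3-methylbut-2-en-1-yl)chroman-3-yl]but-3-en-2-one | COc1c(CC=C(C)C)c(OCOC)cc2c1C[C@H](/C=C/C(=O)C=[N+]=[N-])CO2 | intermediate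
20 | ethyl 4-methylpent-3-enoate | CCOC(=O)CC=C(C)C | starting material
21 | lithium 1,1-dibromo-5-methylhexa-1,4-dien-2-olate | CC(C)=CCC([O-])=C(Br)Br.[Li+] | intermediate
22 | lithium 5-methylhex-4-en-1-yn-1-olate | CC(C)=CCC#C[O-].[Li+] | intermediate
23 | triisopropyl[(5-methylhex-4-en-1-yn-1-yl)oxy]silane | CC(C)=CCC#CO[Si](C(C)C)(C(C)C)C(C)C | intermediate
24 | (3E)-4-[(3R)-5-methoxy-7-(methoxymethoxy)-6-(3-methylbut-2-en-1-yl)chroman-3-yl]buta-1,3-dien-1-one (vinylketene) | COc1c(CC=C(C)C)c(OCOC)cc2c1C[C@H](/C=C/C=C=O)CO2 | intermediate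
25 | 4-{(E)-2-[(3R)-5-methoxy-7-(methoxymethoxy)-6-(3-methylbut-2-en-1-yl)chroman-3-yl]ethenyl}-2-(3-methylbut-2-en-1-yl)-3-(triisopropylsilyloxy)cyclobut-2-en-1-one (ring sp3 carbon unassigned) | COc1c(CC=C(C)C)c(OCOC)cc2c1C[C@H](/C=C/C1C(=O)C(CC=C(C)C)=C1O[Si](C(C)C)(C(C)C)C(C)C)CO2 | intermediate
26 | dienylketene O=C=C(prenyl)–C(OTIPS)=CH–CH=CH–(chroman-3-yl), ketene carbon and alkenyl chain cis on the central double bond, ring A as in 19 | COc1c(CC=C(C)C)c(OCOC)cc2c1C[C@H](/C=C/C=C(/O[Si](C(C)C)(C(C)C)C(C)C)C(CC=C(C)C)=C=O)CO2 | intermediate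
27 | 6-[(3R)-5-methoxy-7-(methoxymethoxy)-6-(3-methylbut-2-en-1-yl)chroman-3-yl]-2-(3-methylbut-2-en-1-yl)-3-(triisopropylsilyloxy)cyclohexa-2,4-dien-1-one (C6 unassigned) | COc1c(CC=C(C)C)c(OCOC)cc2c1C[C@H](C1C=CC(O[Si](C(C)C)(C(C)C)C(C)C)=C(CC=C(C)C)C1=O)CO2 | intermediate
28 | licoricidin 7-O-methoxymethyl 4'-O-triisopropylsilyl ether = 6-[(3R)-5-methoxy-7-(methoxymethoxy)-6-(3-methylbut-2-en-1-yl)chroman-3-yl]-2-(3-methylbut-2-en-1-yl)-3-(triisopropylsilyloxy)phenol | COc1c(CC=C(C)C)c(OCOC)cc2c1C[C@H](c1ccc(O[Si](C(C)C)(C(C)C)C(C)C)c(CC=C(C)C)c1O)CO2 | intermediate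
29 | licoricidin 7,2'-bis-O-trimethylsilyl 4'-O-triisopropylsilyl ether, (3R) | COc1c(CC=C(C)C)c(O[Si](C)(C)C)cc2c1C[C@H](c1ccc(O[Si](C(C)C)(C(C)C)C(C)C)c(CC=C(C)C)c1O[Si](C)(C)C)CO2 | intermediate
30 | licoricidin 4'-O-triisopropylsilyl ether, (3R) | COc1c(CC=C(C)C)c(O)cc2c1C[C@H](c1ccc(O[Si](C(C)C)(C(C)C)C(C)C)c(CC=C(C)C)c1O)CO2 | intermediate
31 | licoricidin, (3R) | COc1c(CC=C(C)C)c(O)cc2c1C[C@H](c1ccc(O)c(CC=C(C)C)c1O)CO2 | target

## Step count

Total step count: 15. Longest linear sequence: 14 (steps 1–11 and 13–15); step 12 is the side branch.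

## Steps most likely to fail

**Step 13.**
- What may go wrong: light may isomerise the enone or ketene 24 from E to Z, after which a 1,5-hydrogen shift from C3 drains the ketene. The ring A chromophore may also screen the lamp, and unreacted ketene may acylate the phenol already formed.
- Fallback: the ketene is made storable and the C–C bond formation becomes ionic.
- It sets out from 19. C-silylation (TIPSOTf, i-Pr2NEt, Et2O/hexane, 0 °C → rt) gives the α-silyl diazo ketone F1.
- Photochemical Wolff rearrangement of F1 (300 nm, benzene) gives the (triisopropylsilyl)vinylketene F2, a member of a ketene class that can be chromatographed.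
- Ynolate 22, released from 23 with MeLi in THF, is then C-acylated by F2.
- Six-electron ring closure, tautomerisation and a 1,3 carbon-to-oxygen shift of the silyl group follow in the same flask and place the TIPS group on O4'.
- The route is rejoined at 28.

**Step 8.**
- What may go wrong: facial selectivity may be poor, or turnover slow, because the 5-methoxy group crowds C4.
- Fallback: catalyst control is replaced by separation of covalent diastereomers.
- It sets out from acid 13 of insufficient enantiomeric purity. PivCl and Et3N in THF give the mixed pivalic anhydride F3.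
- (4S)-4-benzyl-1,3-oxazolidin-2-one with LiCl and Et3N converts F3 into the (3S,4S)-imide F4 and its C3 epimer, the (3R,4S)-imide F5, which are separated by chromatography or crystallisation.
- LiBH4 (THF/MeOH, 0 °C) cleaves F4 reductively to alcohol 14, where the route is rejoined.

**Step 12.**
- What may go wrong: the doubly activated α-CH2 of 20 may transfer a proton to LiCHBr2 or LiTMP (dienolate formation, drift of the alkene into conjugation) in place of addition to the ester carbonyl.
- Fallback: the ynolate is made by oxidising an acetylide and not by rearrangement.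
- It starts from no numbered compound. It replaces starting material 20 by commercial 1-bromo-3-methylbut-2-ene F6.
- F6 with HC≡CMgBr and catalytic CuCl in THF gives 5-methylhex-4-en-1-yne F7.
- n-BuLi (THF, −78 °C) gives the lithium acetylide F8.
- Lithium tert-butyl peroxide (t-BuOOH, LiN(SiMe3)2) transfers oxygen to F8 and gives ynolate 22.
- TIPSOTf at −78 °C then gives 23, where the route is rejoined.

## Further compounds

F1 | step 13 | (3E)-1-diazo-4-[(3R)-5-methoxy-7-(methoxymethoxy)-6-(3-methylbut-2-en-1-yl)chroman-3-yl]-1-(triisopropylsilyl)but-3-en-2-one | COc1c(CC=C(C)C)c(OCOC)cc2c1C[C@H](/C=C/C(=O)C(=[N+]=[N-])[Si](C(C)C)(C(C)C)C(C)C)CO2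
F2 | step 13 | (3E)-4-[(3R)-5-methoxy-7-(methoxymethoxy)-6-(3-methylbut-2-en-1-yl)chroman-3-yl]-2-(triisopropylsilyl)buta-1,3-dien-1-one | COc1c(CC=C(C)C)c(OCOC)cc2c1C[C@H](/C=C/C(=C=O)[Si](C(C)C)(C(C)C)C(C)C)CO2
F3 | step 8 | (3S)-5-methoxy-7-(methoxymethoxy)-6-(3-methylbut-2-en-1-yl)chroman-3-carboxylic pivalic anhydride | COc1c(CC=C(C)C)c(OCOC)cc2c1C[C@H](C(=O)OC(=O)C(C)(C)C)CO2
F4 | step 8 | (4S)-4-benzyl-3-{[(3S)-5-methoxy-7-(methoxymethoxy)-6-(3-methylbut-2-en-1-yl)chroman-3-yl]carbonyl}-1,3-oxazolidin-2-one | COc1c(CC=C(C)C)c(OCOC)cc2c1C[C@H](C(=O)N1[C@@H](Cc3ccccc3)COC1=O)CO2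
F5 | step 8 | (4S)-4-benzyl-3-{[(3R)-5-methoxy-7-(methoxymethoxy)-6-(3-methylbut-2-en-1-yl)chroman-3-yl]carbonyl}-1,3-oxazolidin-2-one | COc1c(CC=C(C)C)c(OCOC)cc2c1C[C@@H](C(=O)N1[C@@H](Cc3ccccc3)COC1=O)CO2
F6 | step 12 | 1-bromo-3-methylbut-2-ene | CC(C)=CCBr
F7 | step 12 | 5-methylhex-4-en-1-yne | C#CCC=C(C)C
F8 | step 12 | (5-methylhex-4-en-1-yn-1-yl)lithium | [Li]C#CCC=C(C)C
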